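**Retrosynthetic overview**

- The strategy rests on ring A: C4a and C8a are adjacent carbons that carry the C4 carbonyl carbon and O1, and C5, C6, C7 and C8 all bear oxygen. A mirror-symmetric 3,4,5,6-tetramethoxybenzyne can therefore supply C4a and C8a with all four oxygens already in place.
- Key disconnection: O1–C8a and C4–C4a (the aryne inserts into the O–C(=O) bond of a 3-aryl-2,3-dimethoxyacrylic acid) plus O1–C2 (the phenoxide displaces the β-methoxy group). Ring C is the only ring formed; rings A and B arrive intact.
- Aryne precursor: an o-silylaryl triflate made from 1,2,3,4-tetramethoxybenzene by hydroxylation, bromination and retro-Brook/triflation.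
- Acid: from 3,4-bis(benzyloxy)benzaldehyde by Dakin oxidation, O-methylation, formylation, aldol addition of methyl methoxyacetate, oxidation, enol O-methylation and saponification.
- End game: BCl3 removes the 5-methyl ether (chelated to C4=O) and both benzyl ethers.

Key step: step 11

Assumption: the dimethoxyacrylic acid and its methyl ester are drawn as the E isomers; the Z isomers would serve equally in the key step, and the aldol adduct is carried as a racemic diastereomer mixture because its stereocentres are removed again.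

**Route**

Step 1
Reactants: 1 1,2,3,4-tetramethoxybenzene
Product: 4 2,3,4,5-tetramethoxyphenol, via aryllithium 2 (not isolated), via dimethyl arylboronate 3 (not isolated)
Conditions: n-BuLi, TMEDA, THF, 0 °C; B(OMe)3, −78 °C → rt; 30% H2O2, AcOH, 0 °C → rt
Reagents that add atoms: hydrogen peroxide, OO
Why: Directed ortho-lithiation can only take one of the two equivalent ring hydrogens next to a methoxy group, and borylation followed by oxidative boron-to-oxygen aryl shift gives the phenol (lithiation–borylation–oxidation).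

Step 2
Reactants: 4 2,3,4,5-tetramethoxyphenol
Product: 5 2-bromo-3,4,5,6-tetramethoxyphenol
Conditions: NBS, MeCN, −20 → 0 °C, dark
Reagents that add atoms: N-bromosuccinimide, O=C1CCC(=O)N1Br
Why: Electrophilic aromatic bromination has a single free ring position available, and it lies ortho to the activating hydroxyl group.

Step 3
Reactants: 5 2-bromo-3,4,5,6-tetramethoxyphenol
Product: 8 2,3,4,5-tetramethoxy-6-(trimethylsilyl)phenyl trifluoromethanesulfonate, via aryl trimethylsilyl ether 6 (not isolated), via lithium silylphenoxide 7 (not isolated)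
Conditions: (Me3Si)2NH, THF, 70 °C, then evaporate; n-BuLi, THF, −78 °C; Tf2O, −78 → 0 °C
Reagents that add atoms: hexamethyldisilazane, C[Si](C)(C)N[Si](C)(C)C; trifluoromethanesulfonic anhydride, O=S(=O)(OS(=O)(=O)C(F)(F)F)C(F)(F)F
Why: O-silylation, bromine–lithium exchange, 1,3 oxygen-to-carbon silyl shift (retro-Brook rearrangement) and O-triflation of the resulting phenoxide form the standard sequence to o-silylaryl triflates, as used for other methoxy-flanked aryne precursors.

Step 4
Reactants: 9 3,4-bis(benzyloxy)benzaldehyde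
Product: 11 3,4-bis(benzyloxy)phenol, via aryl formate 10 (not isolated)
Conditions: mCPBA, CH2Cl2, rt; aq. NaHCO3 wash; K2CO3 (cat.), MeOH, rt
Reagents that add atoms: 3-chloroperoxybenzoic acid, OOC(=O)c1cccc(Cl)c1
Why: Baeyer–Villiger oxidation of an electron-rich benzaldehyde proceeds with aryl migration to the formate, which methanolysis cleaves (Dakin-type oxidation).

Step 5
Reactants: 11 3,4-bis(benzyloxy)phenol
Product: 12 1,2-bis(benzyloxy)-4-methoxybenzene
Conditions: MeI, K2CO3, acetone, reflux
Reagents that add atoms: iodomethane, CI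
Why: Williamson etherification of the phenoxide, with nothing else in the molecule that can be alkylated.

Step 6
Reactants: 12 1,2-bis(benzyloxy)-4-methoxybenzene
Product: 14 4,5-bis(benzyloxy)-2-methoxybenzaldehyde, via iminium chloride 13 (not isolated)
Conditions: POCl3, DMF, 0 → 60 °C; then aq. NaOAc
Reagents that add atoms: N,N-dimethylformamide, CN(C)C=O; water, O
Why: Vilsmeier–Haack formylation attacks the position ortho to the methoxy group and para to a benzyloxy group, the most activated and least hindered site of a 1,2,4-trialkoxybenzene.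

Step 7
Reactants: 14 4,5-bis(benzyloxy)-2-methoxybenzaldehyde; 15 methyl methoxyacetate
Product: 17 methyl 3-[4,5-bis(benzyloxy)-2-methoxyphenyl]-3-hydroxy-2-methoxypropanoate, via lithium ester enolate 16 (not isolated)
Conditions: LiN(i-Pr)2, THF, −78 °C, then 14; aq. NH4Cl
Reagents that add atoms: none
Why: Aldol addition of a preformed lithium ester enolate to a non-enolisable aldehyde; the two new stereocentres are formed without control as a racemic diastereomer mixture because steps 8 and 9 remove both.

Step 8
Reactants: 17 methyl 3-[4,5-bis(benzyloxy)-2-methoxyphenyl]-3-hydroxy-2-methoxypropanoate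
Product: 18 methyl 3-[4,5-bis(benzyloxy)-2-methoxyphenyl]-2-methoxy-3-oxopropanoate
Conditions: Dess–Martin periodinane, CH2Cl2, rt
Reagents that add atoms: none
Why: Dess–Martin oxidation converts the benzylic secondary alcohol into the β-keto ester under neutral conditions that leave the benzyl ethers untouched.

Step 9
Reactants: 18 methyl 3-[4,5-bis(benzyloxy)-2-methoxyphenyl]-2-methoxy-3-oxopropanoate
Product: 19 methyl (E)-3-[4,5-bis(benzyloxy)-2-methoxyphenyl]-2,3-dimethoxyprop-2-enoate
Conditions: Cs2CO3, Me2SO4, DMF, 0 °C → rt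
Reagents that add atoms: dimethyl sulfate, COS(=O)(=O)OC
Why: O-alkylation of a β-keto ester enolate is favoured by a hard methylating agent acting on the weakly paired cesium enolate in a dipolar aprotic solvent, and the α-methoxy group hinders the carbon terminus.

Step 10
Reactants: 19 methyl (E)-3-[4,5-bis(benzyloxy)-2-methoxyphenyl]-2,3-dimethoxyprop-2-enoate
Product: 20 (E)-3-[4,5-bis(benzyloxy)-2-methoxyphenyl]-2,3-dimethoxyprop-2-enoic acid
Conditions: LiOH, THF/MeOH/H2O, 40 °C; then cold dilute HCl to pH 3–4
Reagents that add atoms: lithium hydroxide, [Li+].[OH-]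
Why: Saponification should proceed at the acyl carbon because the fully substituted β-carbon is deactivated by two donor methoxy groups, and cold, mild acidification spares the enol ether.

Step 11
Reactants: 8 2,3,4,5-tetramethoxy-6-(trimethylsilyl)phenyl trifluoromethanesulfonate; 20 (E)-3-[4,5-bis(benzyloxy)-2-methoxyphenyl]-2,3-dimethoxyprop-2-enoic acid
Product: 23 2-[4,5-bis(benzyloxy)-2-methoxyphenyl]-3,5,6,7,8-pentamethoxy-4H-chromen-4-one, via tetramethoxybenzyne 21 (not isolated), via cesium acylphenoxide 22 (not isolated)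
Conditions: 8 (2 equiv), anhydrous CsF (5 equiv), THF, sealed tube, 125 °C
Reagents that add atoms: none
Why: Fluoride strips the silyl group from 8 and triflate leaves, giving the mirror-symmetric aryne 21; the cesium carboxylate of 20 adds to it, the resulting ortho aryl anion attacks the carbonyl of the freshly formed aryl ester in a 4-exo-trig sense, and collapse of the strained alkoxide moves the acyl group from oxygen to carbon to give the o-acylphenoxide 22, so that O1–C8a and C4–C4a arise by a formal σ-insertion of the aryne into the O–C(=O) bond. The closest known reaction type is the fluoride-triggered insertion of arynes into the C–O bond of carboxylic acids to give o-hydroxyaryl ketones, with ring closure in the same flask to chromanones, flavones and xanthones. Ring C then closes by 6-endo-trig addition of the phenoxide oxygen to the β-carbon of the β-methoxy enone followed by loss of methoxide (O1–C2), an addition–elimination that keeps the 3-methoxy group and is driven by formation of the pyranone. No stereocentre is formed, and the alkene geometry of 20 is immaterial because the β-carbon becomes tetrahedral before methoxide departs. Regiochemistry does not arise since both aryne carbons of 21 are equivalent; the step does need acyl transfer to outrun protonation of the aryl anion (which would stop at the aryl ester) and conjugate attack at the β-carbon (which would lead to a coumarin), and the hot aprotic THF medium with excess CsF together with the in-plane carbanion sitting next to the ester carbonyl should secure this. Because the nucleophile is a carboxylate, attack on the aryne can occur only through oxygen, unlike the carbon attack seen with β-keto ester enolates.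

Step 12
Reactants: 23 2-[4,5-bis(benzyloxy)-2-methoxyphenyl]-3,5,6,7,8-pentamethoxy-4H-chromen-4-one
Product: 24 2-(4,5-dihydroxy-2-methoxyphenyl)-5-hydroxy-3,6,7,8-tetramethoxy-4H-chromen-4-one (5,4',5'-trihydroxy-3,6,7,8,2'-pentamethoxyflavone)
Conditions: BCl3, C6HMe5, CH2Cl2, −78 → 0 °C; then H2O
Reagents that add atoms: none
Why: Lewis-acid ether cleavage in which BCl3 removes the benzyl groups at low temperature with pentamethylbenzene trapping the benzyl cations, and demethylates only the 5-methoxy group because it alone forms a six-membered chelate with the C4 carbonyl.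

**Compound list**

1 | 1,2,3,4-tetramethoxybenzene | COc1ccc(OC)c(OC)c1OC | starting material
2 | (2,3,4,5-tetramethoxyphenyl)lithium | [Li]c1cc(OC)c(OC)c(OC)c1OC | intermediate
3 | dimethyl (2,3,4,5-tetramethoxyphenyl)boronate | COB(OC)c1cc(OC)c(OC)c(OC)c1OC | intermediate
4 | 2,3,4,5-tetramethoxyphenol | Oc1cc(OC)c(OC)c(OC)c1OC | intermediate
5 | 2-bromo-3,4,5,6-tetramethoxyphenol | Oc1c(Br)c(OC)c(OC)c(OC)c1OC | intermediate
6 | (2-bromo-3,4,5,6-tetramethoxyphenoxy)trimethylsilane | C[Si](C)(C)Oc1c(Br)c(OC)c(OC)c(OC)c1OC | intermediate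
7 | lithium 2,3,4,5-tetramethoxy-6-(trimethylsilyl)phenolate | [Li+].[O-]c1c([Si](C)(C)C)c(OC)c(OC)c(OC)c1OC | intermediate
8 | 2,3,4,5-tetramethoxy-6-(trimethylsilyl)phenyl trifluoromethanesulfonate | COc1c(OC)c(OC)c(OC)c(OS(=O)(=O)C(F)(F)F)c1[Si](C)(C)C | intermediate
9 | 3,4-bis(benzyloxy)benzaldehyde | O=Cc1ccc(OCc2ccccc2)c(OCc2ccccc2)c1 | starting material
10 | 3,4-bis(benzyloxy)phenyl formate | O=COc1ccc(OCc2ccccc2)c(OCc2ccccc2)c1 | intermediate
11 | 3,4-bis(benzyloxy)phenol | Oc1ccc(OCc2ccccc2)c(OCc2ccccc2)c1 | intermediate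
12 | 1,2-bis(benzyloxy)-4-methoxybenzene | COc1ccc(OCc2ccccc2)c(OCc2ccccc2)c1 | intermediate
13 | N-{[4,5-bis(benzyloxy)-2-methoxyphenyl]methylidene}-N-methylmethanaminium chloride | C[N+](C)=Cc1cc(OCc2ccccc2)c(OCc2ccccc2)cc1OC.[Cl-] | intermediate
14 | 4,5-bis(benzyloxy)-2-methoxybenzaldehyde | COc1cc(OCc2ccccc2)c(OCc2ccccc2)cc1C=O | intermediate
15 | methyl methoxyacetate | COCC(=O)OC | starting material
16 | lithium 1,2-dimethoxyethen-1-olate | COC=C([O-])OC.[Li+] | intermediate
17 | methyl 3-[4,5-bis(benzyloxy)-2-methoxyphenyl]-3-hydroxy-2-methoxypropanoate (racemic diastereomer mixture) | COC(=O)C(OC)C(O)c1cc(OCc2ccccc2)c(OCc2ccccc2)cc1OC | intermediate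
18 | methyl 3-[4,5-bis(benzyloxy)-2-methoxyphenyl]-2-methoxy-3-oxopropanoate | COC(=O)C(OC)C(=O)c1cc(OCc2ccccc2)c(OCc2ccccc2)cc1OC | intermediate
19 | methyl (E)-3-[4,5-bis(benzyloxy)-2-methoxyphenyl]-2,3-dimethoxyprop-2-enoate | CO/C(=C(/OC)C(=O)OC)c1cc(OCc2ccccc2)c(OCc2ccccc2)cc1OC | intermediate
20 | (E)-3-[4,5-bis(benzyloxy)-2-methoxyphenyl]-2,3-dimethoxyprop-2-enoic acid | CO/C(=C(/OC)C(=O)O)c1cc(OCc2ccccc2)c(OCc2ccccc2)cc1OC | intermediate
21 | 3,4,5,6-tetramethoxybenzyne | COC1=C(OC)C(OC)=C(OC)C#C1 | intermediate
22 | cesium 2-{(E)-3-[4,5-bis(benzyloxy)-2-methoxyphenyl]-2,3-dimethoxyprop-2-enoyl}-3,4,5,6-tetramethoxyphenolate | CO/C(=C(/OC)C(=O)c1c([O-])c(OC)c(OC)c(OC)c1OC)c1cc(OCc2ccccc2)c(OCc2ccccc2)cc1OC.[Cs+] | intermediate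
23 | 2-[4,5-bis(benzyloxy)-2-methoxyphenyl]-3,5,6,7,8-pentamethoxy-4H-chromen-4-one | COc1cc(OCc2ccccc2)c(OCc2ccccc2)cc1-c1oc2c(OC)c(OC)c(OC)c(OC)c2c(=O)c1OC | intermediate
24 | 2-(4,5-dihydroxy-2-methoxyphenyl)-5-hydroxy-3,6,7,8-tetramethoxy-4H-chromen-4-one | COc1cc(O)c(O)cc1-c1oc2c(OC)c(OC)c(OC)c(O)c2c(=O)c1OC | target

**Step count**

Total: 12 steps. Longest linear sequence: 9 steps (steps 4 to 12, from 3,4-bis(benzyloxy)benzaldehyde).

**Steps most likely to fail**

1. Step 11. The aryl anion may be protonated before acyl transfer, so that the sequence stops at the aryl ester. The hindered carboxylate may also fail to trap the electron-rich aryne, and released methoxide may consume aryne. If only the open-chain o-hydroxyaryl ketone accumulates, brief acid treatment should close it to 23. The full fallback is the classical diketone route, setting out from 4 and 14 and returning at 23. C-acylation of 4 at its only free position with methoxyacetic acid and BF3·OEt2 should give 1-(2-hydroxy-3,4,5,6-tetramethoxyphenyl)-2-methoxyethan-1-one F1. Pinnick oxidation of 14 (NaClO2, NaH2PO4, 2-methyl-2-butene) should give 4,5-bis(benzyloxy)-2-methoxybenzoic acid F2. Esterification of F1 with F2 (EDC, DMAP) should give 2-(methoxyacetyl)-3,4,5,6-tetramethoxyphenyl 4,5-bis(benzyloxy)-2-methoxybenzoate F3. Baker–Venkataraman rearrangement (KOt-Bu, THF) should give 1-[4,5-bis(benzyloxy)-2-methoxyphenyl]-3-(2-hydroxy-3,4,5,6-tetramethoxyphenyl)-2-methoxypropane-1,3-dione F4. Cyclodehydration (TsOH, toluene, 80 °C) should then give 23.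

2. Step 9. The ambident enolate may be methylated at carbon, or the hindered enolate may react incompletely. The fallback avoids the enol ether altogether; it sets out from 14 and 15 and returns at 23. NaOMe-mediated condensation should give methyl (Z)-3-[4,5-bis(benzyloxy)-2-methoxyphenyl]-2-methoxyprop-2-enoate F5. Saponification with LiOH should give (Z)-3-[4,5-bis(benzyloxy)-2-methoxyphenyl]-2-methoxyprop-2-enoic acid F6. Aryne insertion with 8 (CsF, THF, 125 °C) followed by oxa-Michael closure in the same flask should give 2-[4,5-bis(benzyloxy)-2-methoxyphenyl]-3,5,6,7,8-pentamethoxychroman-4-one F7 as a diastereomer mixture. Dehydrogenation (I2, DMSO, 110 °C) should then give 23.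

3. Step 12. Once the 5-O–boron chelate has formed, further demethylation at the neighbouring 6-methoxy or the 3-methoxy group may follow, and benzyl cations may be transferred to the electron-rich rings. The fallback separates the two deprotections; it sets out from 23 and returns at 24. Hydrogenolysis (H2, Pd/C, EtOAc/MeOH) should give 2-(4,5-dihydroxy-2-methoxyphenyl)-3,5,6,7,8-pentamethoxy-4H-chromen-4-one F8. Chelation-controlled mono-demethylation with a limited amount of AlCl3 in MeCN at rt should then give 24.

**Further compounds**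

F1 | step 11 | 1-(2-hydroxy-3,4,5,6-tetramethoxyphenyl)-2-methoxyethan-1-one | COCC(=O)c1c(O)c(OC)c(OC)c(OC)c1OC
F2 | step 11 | 4,5-bis(benzyloxy)-2-methoxybenzoic acid | COc1cc(OCc2ccccc2)c(OCc2ccccc2)cc1C(=O)O
F3 | step 11 | 2-(methoxyacetyl)-3,4,5,6-tetramethoxyphenyl 4,5-bis(benzyloxy)-2-methoxybenzoate | COCC(=O)c1c(OC(=O)c2cc(OCc3ccccc3)c(OCc3ccccc3)cc2OC)c(OC)c(OC)c(OC)c1OC
F4 | step 11 | 1-[4,5-bis(benzyloxy)-2-methoxyphenyl]-3-(2-hydroxy-3,4,5,6-tetramethoxyphenyl)-2-methoxypropane-1,3-dione | COC(C(=O)c1cc(OCc2ccccc2)c(OCc2ccccc2)cc1OC)C(=O)c1c(O)c(OC)c(OC)c(OC)c1OC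
F5 | step 9 | methyl (Z)-3-[4,5-bis(benzyloxy)-2-methoxyphenyl]-2-methoxyprop-2-enoate | COC(=O)/C(OC)=C/c1cc(OCc2ccccc2)c(OCc2ccccc2)cc1OC
F6 | step 9 | (Z)-3-[4,5-bis(benzyloxy)-2-methoxyphenyl]-2-methoxyprop-2-enoic acid | OC(=O)/C(OC)=C/c1cc(OCc2ccccc2)c(OCc2ccccc2)cc1OC
F7 | step 9 | 2-[4,5-bis(benzyloxy)-2-methoxyphenyl]-3,5,6,7,8-pentamethoxychroman-4-one (diastereomer mixture) | COc1cc(OCc2ccccc2)c(OCc2ccccc2)cc1C1Oc2c(OC)c(OC)c(OC)c(OC)c2C(=O)C1OC
F8 | step 12 | 2-(4,5-dihydroxy-2-methoxyphenyl)-3,5,6,7,8-pentamethoxy-4H-chromen-4-one | COc1cc(O)c(O)cc1-c1oc2c(OC)c(OC)c(OC)c(OC)c2c(=O)c1OC
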